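**Retrosynthetic overview**
1. The target is cut into two molecules of one bibenzyl resorcinol, 5-[2-(2-methoxyphenyl)ethyl]-2-methylbenzene-1,3-diol. The biquinone C–C bond and both new ring oxygens are installed together in one aerobic oxidation/coupling cascade that mirrors the presumed biogenesis (dihydrostilbene → hydroxyquinone → phenol/quinone coupling).
2. The resorcinol comes from its dihydro form, a 2-methyl-5-substituted cyclohexane-1,3-dione, by dehydrogenative aromatisation.
3. The dione comes from an ethyl enone and dimethyl malonate by a polyketide-style ring assembly (malonate extender, carbonyl-condensation ring closure, loss of CO2), with no protecting groups.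
4. The enone comes from 3-(2-methoxyphenyl)propanal and diethyl (2-oxobutyl)phosphonate by olefination.
5. Ring order: the anisole ring is bought; each six-membered carbocycle is built in the annulation, aromatised, and only then oxidised to the quinone and joined. No ring is formed in the dimerisation.

Assumption: the SMILES carries no stereodescriptor and the molecule has no stereocentre; the configuration of the hindered biquinone axis is not specified, so the target is made as drawn, without axial stereocontrol.

**Step 1**
Reactants: 1 3-(2-methoxyphenyl)propanal; 2 diethyl (2-oxobutyl)phosphonate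
Product: 3 (E)-7-(2-methoxyphenyl)hept-4-en-3-one
Conditions: 2, NaH (1.05 equiv), THF, 0 °C; then 1, 0 °C → rt
Reagents that add atoms: none
Why: Horner–Wadsworth–Emmons olefination of the stabilised β-ketophosphonate anion with the unhindered aldehyde gives the (E)-enone under thermodynamic control, and no stereocentre is formed.

**Step 2**
Reactants: 3 (E)-7-(2-methoxyphenyl)hept-4-en-3-one; 4 dimethyl malonate
Product: 8 5-[2-(2-methoxyphenyl)ethyl]-2-methylcyclohexane-1,3-dione, via Michael adduct 5 (not isolated), via cyclic keto ester 6 (not isolated), via keto acid 7 (not isolated)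
Conditions: NaOMe (1.2 equiv), MeOH, reflux; then 2 M NaOH (aq), reflux; then conc. HCl to pH 1, 80 °C
Reagents that add atoms: none
Why: This is the dimedone-type tandem Michael addition/Claisen (Dieckmann-type) annulation, in which malonate adds to the enone β-carbon and the ethyl-ketone α′-carbon closes the only possible six-membered ring on a malonate ester, driven by the stabilised β-diketone enolate; saponification and acid decarboxylation of the β-keto acid then give the dione, whose stereocentres are irrelevant because aromatisation erases them.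

**Step 3**
Reactants: 8 5-[2-(2-methoxyphenyl)ethyl]-2-methylcyclohexane-1,3-dione
Product: 9 5-[2-(2-methoxyphenyl)ethyl]-2-methylbenzene-1,3-diol
Conditions: 10% Pd/C (5 mol % Pd), triglyme, 200 °C, N2 sweep
Reagents that add atoms: none
Why: Heterogeneous palladium-catalysed acceptorless dehydrogenation of the enolised cyclohexane-1,3-dione (loss of one H2) is driven by aromatisation to the resorcinol, the N2 sweep removing H2 so that hydrogenolysis is suppressed; no stereocentre remains.

**Step 4**
Reactants: 9 5-[2-(2-methoxyphenyl)ethyl]-2-methylbenzene-1,3-diol (two molecules)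
Product: 13 4,4'-dihydroxy-2,2'-bis[2-(2-methoxyphenyl)ethyl]-5,5'-dimethyl-[1,1'-bi(cyclohexa-1,4-diene)]-3,3',6,6'-tetrone, via hydroxyquinone 10 (not isolated), via biaryl pentol 11 (not isolated), via arylquinone 12 (not isolated)
Conditions: KOH (6 equiv), EtOH/H2O (4:1), 0 °C, O2 (0.5 equiv, gas burette); then Ar, rt; then O2 (1 atm), 0 °C → rt; then 1 M HCl
Reagents that add atoms: dioxygen, O=O
Why: Proposed new method: the resorcinol dianion is autoxidised by O2 at the carbon para to one phenolate (phenoxyl radical/superoxide recombination, 4-hydroperoxydienone, loss of water) to hydroxyquinone 10; under argon its only free ring carbon (C5, β to the C1 carbonyl) is attacked by the only free nucleophilic carbon of the remaining resorcinol dianion to give biaryl 11; readmitted O2 oxidises the triol ring to the quinone 12 (O2 → H2O2) and oxygenates the second resorcinol ring as it did the first, so the substitution pattern dictates every bond-forming site, no stereocentre arises, and 13, with no free ring position, is the end point; the closest known reaction type is the Beam-type alkaline aerobic oxidation of 2-substituted 5-alkylresorcinols to 2-hydroxy-1,4-benzoquinones, in which C–C linked dimers of this connectivity appear as co-products, combined with the conjugate addition of phenolates to quinones.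

**Compound list**
1 | 3-(2-methoxyphenyl)propanal | COc1ccccc1CCC=O | starting material
2 | diethyl (2-oxobutyl)phosphonate | CCC(=O)CP(=O)(OCC)OCC | starting material
3 | (E)-7-(2-methoxyphenyl)hept-4-en-3-one | CCC(=O)/C=C/CCc1ccccc1OC | intermediate
4 | dimethyl malonate | COC(=O)CC(=O)OC | starting material
5 | dimethyl 2-[1-(2-methoxyphenyl)-5-oxoheptan-3-yl]propanedioate (racemic) | CCC(=O)CC(CCc1ccccc1OC)C(C(=O)OC)C(=O)OC | intermediate
6 | methyl 6-[2-(2-methoxyphenyl)ethyl]-3-methyl-2,4-dioxocyclohexane-1-carboxylate (racemic stereoisomer mixture, present as its sodium enolate) | COC(=O)C1C(CCc2ccccc2OC)CC(=O)C(C)C1=O | intermediate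
7 | 6-[2-(2-methoxyphenyl)ethyl]-3-methyl-2,4-dioxocyclohexane-1-carboxylic acid (racemic stereoisomer mixture) | OC(=O)C1C(CCc2ccccc2OC)CC(=O)C(C)C1=O | intermediate
8 | 5-[2-(2-methoxyphenyl)ethyl]-2-methylcyclohexane-1,3-dione (largely enolised, stereochemistry irrelevant) | CC1C(=O)CC(CCc2ccccc2OC)CC1=O | intermediate
9 | 5-[2-(2-methoxyphenyl)ethyl]-2-methylbenzene-1,3-diol | Cc1c(O)cc(CCc2ccccc2OC)cc1O | intermediate
10 | 2-hydroxy-6-[2-(2-methoxyphenyl)ethyl]-3-methylcyclohexa-2,5-diene-1,4-dione | CC1=C(O)C(=O)C(CCc2ccccc2OC)=CC1=O | intermediate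
11 | 6,6'-bis[2-(2-methoxyphenyl)ethyl]-3,3'-dimethyl-[1,1'-biphenyl]-2,2',4,4',5-pentol | Cc1c(O)c(O)c(CCc2ccccc2OC)c(-c2c(CCc3ccccc3OC)cc(O)c(C)c2O)c1O | intermediate
12 | 5-{2,4-dihydroxy-6-[2-(2-methoxyphenyl)ethyl]-3-methylphenyl}-2-hydroxy-6-[2-(2-methoxyphenyl)ethyl]-3-methylcyclohexa-2,5-diene-1,4-dione | CC1=C(O)C(=O)C(CCc2ccccc2OC)=C(c2c(CCc3ccccc3OC)cc(O)c(C)c2O)C1=O | intermediate
13 | 4,4'-dihydroxy-2,2'-bis[2-(2-methoxyphenyl)ethyl]-5,5'-dimethyl-[1,1'-bi(cyclohexa-1,4-diene)]-3,3',6,6'-tetrone | COc1ccccc1CCC1=C(C2=C(CCc3ccccc3OC)C(=O)C(O)=C(C)C2=O)C(=O)C(C)=C(O)C1=O | target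

**Total step count:** 4
**Longest linear sequence:** 4 steps (1 → 3 → 8 → 9 → 13)

**Steps most likely to fail**

First, step 4. The cascade can stall at monomeric hydroxyquinone 10, the free position of the resorcinol ring in 11 or 12 can add a further quinone to give oligomers, and hydroxide or the peroxide formed can degrade the quinones. The fallback sets out from 9 and comes back at 13. Compound 9 is oxidised to completion with (KSO3)2NO (2.2 equiv, aq. KH2PO4/acetone, 0 °C, Teuber oxidation) and hydroxyquinone 10 is isolated. Half of it is reduced with aqueous Na2S2O4 to 6-[2-(2-methoxyphenyl)ethyl]-3-methylbenzene-1,2,4-triol F1. F1 and 10 (1:1) are stirred in degassed AcOH with catalytic H2SO4, so that the triol adds through its only free ring carbon to C5 of the quinone and gives 6,6'-bis[2-(2-methoxyphenyl)ethyl]-3,3'-dimethyl-[1,1'-biphenyl]-2,2',4,4',5,5'-hexol F2. F2 is oxidised with FeCl3 in aqueous EtOH to 13. Each partner has exactly one free ring position, so this coupling cannot go beyond the dimer.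

Second, step 3. The liberated H2 can hydrogenolyse a C–O bond or cause disproportionation, and the 2-methyl dione may dehydrogenate sluggishly. The fallback sets out from 8 and comes back at 9. Compound 8 is converted with TMSOTf/Et3N (CH2Cl2, 0 °C) into 5-[2-(2-methoxyphenyl)ethyl]-2-methyl-1,3-bis(trimethylsilyloxy)cyclohexa-1,3-diene F3. This is dehydrogenated with DDQ (benzene, rt) to 5-[2-(2-methoxyphenyl)ethyl]-2-methyl-1,3-bis(trimethylsilyloxy)benzene F4, and the silyl ethers are cleaved with 1 M HCl in THF to give 9.

Third, step 2. The enone can oligomerise or deconjugate under methoxide, and ring closure through the more hindered ethyl α′-carbon can be slow. The fallback sets out from 1 and comes back at 6. Compound 1 is olefinated with trimethyl phosphonoacetate (NaH, THF) to methyl (E)-5-(2-methoxyphenyl)pent-2-enoate F5. F5 is annulated with methyl 3-oxopentanoate (NaOMe, MeOH, reflux): the β-keto ester carbon adds to the enoate and the propionyl CH2 closes the ring on the enoate ester. This gives the same cyclic keto ester 6 as its sodium enolate, which is saponified and decarboxylated to 8 as in the route.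

**Further compounds**
F1 | step 4 | 6-[2-(2-methoxyphenyl)ethyl]-3-methylbenzene-1,2,4-triol | Cc1c(O)c(O)c(CCc2ccccc2OC)cc1O
F2 | step 4 | 6,6'-bis[2-(2-methoxyphenyl)ethyl]-3,3'-dimethyl-[1,1'-biphenyl]-2,2',4,4',5,5'-hexol | Cc1c(O)c(O)c(CCc2ccccc2OC)c(-c2c(CCc3ccccc3OC)c(O)c(O)c(C)c2O)c1O
F3 | step 3 | 5-[2-(2-methoxyphenyl)ethyl]-2-methyl-1,3-bis(trimethylsilyloxy)cyclohexa-1,3-diene (racemic) | CC1=C(O[Si](C)(C)C)CC(CCc2ccccc2OC)C=C1O[Si](C)(C)C
F4 | step 3 | 5-[2-(2-methoxyphenyl)ethyl]-2-methyl-1,3-bis(trimethylsilyloxy)benzene | Cc1c(O[Si](C)(C)C)cc(CCc2ccccc2OC)cc1O[Si](C)(C)C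
F5 | step 2 | methyl (E)-5-(2-methoxyphenyl)pent-2-enoate | COC(=O)/C=C/CCc1ccccc1OC
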